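**Retrosynthetic overview**
1. Ester C–O bond last: target ⇐ diphenolic oxolanylmethanol + 4‑hydroxybenzoic acid (Mitsunobu, phenols left free).
2. Oxolane (the only ring formed, closed in step 5): C3–C4 bond by Pd–H borylative cyclisation of a 1,6‑enyne ether; syn H–Pd addition gives the Z‑benzylidene, C3 is relayed from C2, then C–B → C–OH.
3. Aryl–alkyne bond ⇐ terminal alkyne + 4‑iodo‑2‑methoxyphenol (Sonogashira).
4. Key bond O1–C2 (sets C2): chiral allyl propargyl ether ⇐ racemic allyl propargyl carbonate by iridium‑catalysed enantioconvergent decarboxylative allylic etherification.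
5. Carbonate ⇐ O‑silyl vanillin + vinylmagnesium bromide + propargyl chloroformate.

Assumption: the sense of induction in step 3 is fixed by experiment; the ligand enantiomer that gives the (R)‑ether is used, checked against the sample made by the fallback to step 3.

**Step 1**
Reactants: 1 vanillin
Product: 2 4-[(tert-butyldimethylsilyl)oxy]-3-methoxybenzaldehyde
Conditions: TBSCl (1.1 equiv), imidazole (2.2 equiv), DMF, 0 °C → rt
Reagents that add atoms: tert-butyldimethylsilyl chloride, CC(C)(C)[Si](C)(C)Cl
Why: Imidazole-promoted silylation (silyl ether protection) masks the phenol so that the Grignard reagent, the iridium allyl chemistry and the cross-coupling meet no acidic or nucleophilic ArOH; no stereocentre is involved.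

**Step 2**
Reactants: 2 4-[(tert-butyldimethylsilyl)oxy]-3-methoxybenzaldehyde; 3 vinylmagnesium bromide; 4 propargyl chloroformate
Product: 6 1-{4-[(tert-butyldimethylsilyl)oxy]-3-methoxyphenyl}prop-2-en-1-yl prop-2-yn-1-yl carbonate (racemic), via bromomagnesium allylic alkoxide 5 (not isolated)
Conditions: vinylmagnesium bromide (1.2 equiv), THF, −78 → 0 °C; then propargyl chloroformate (1.3 equiv), −78 °C → rt; NH4Cl work-up, Et3N-deactivated SiO2
Reagents that add atoms: none
Why: Grignard 1,2-addition to the aldehyde followed by O-acylation of the magnesium alkoxide with the chloroformate gives the allylic carbonate in one flask; the carbinol centre is left racemic because step 3 is enantioconvergent.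

**Step 3**
Reactants: 6 1-{4-[(tert-butyldimethylsilyl)oxy]-3-methoxyphenyl}prop-2-en-1-yl prop-2-yn-1-yl carbonate (racemic)
Product: 7 tert-butyl{2-methoxy-4-[(1R)-1-(prop-2-yn-1-yloxy)prop-2-en-1-yl]phenoxy}dimethylsilane
Conditions: [Ir(cod)Cl]2 (2 mol%), BINOL-derived N,N-bis(1-phenylethyl)phosphoramidite (4 mol%), DBU (10 mol%), THF, 25 °C, argon sweep
Reagents that add atoms: none
Why: Proposed new method: iridium-catalysed enantioconvergent decarboxylative allylic etherification of an alkyl allyl carbonate, in which the monovalent iridium–phosphoramidite catalyst ionises either enantiomer (or any rearranged cinnamyl isomer) to a (1-arylallyl)iridium cation and a propargyl carbonate anion, reversible return of that anion racemises the substrate, loss of CO2 leaves a propargyl alkoxide in the ion pair, and its irreversible attack anti to the metal at the aryl-bearing allyl terminus forms the O–C bond and sets the (R) centre with the usual iridium preference for the branched product; the closest known reaction type is iridium-catalysed enantioselective allylic etherification (Tsuji–Trost-type substitution) with preformed alkoxides and its decarboxylative version with aryl allyl carbonates, which to my knowledge has not been shown for an aliphatic propargylic alkoxide released by decarboxylation.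

**Step 4**
Reactants: 7 tert-butyl{2-methoxy-4-[(1R)-1-(prop-2-yn-1-yloxy)prop-2-en-1-yl]phenoxy}dimethylsilane; 8 4-iodo-2-methoxyphenol
Product: 9 4-(3-{[(1R)-1-{4-[(tert-butyldimethylsilyl)oxy]-3-methoxyphenyl}prop-2-en-1-yl]oxy}prop-1-yn-1-yl)-2-methoxyphenol
Conditions: Pd(PPh3)2Cl2 (2 mol%), CuI (4 mol%), Et3N, THF, 25 °C, degassed
Reagents that add atoms: none
Why: Sonogashira coupling of the terminal alkyne with the aryl iodide tolerates the free phenol, the silyl ether and the allylic ether and does not touch the stereocentre.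

**Step 5**
Reactants: 9 4-(3-{[(1R)-1-{4-[(tert-butyldimethylsilyl)oxy]-3-methoxyphenyl}prop-2-en-1-yl]oxy}prop-1-yn-1-yl)-2-methoxyphenol; 10 bis(pinacolato)diboron
Product: 13 [(2R,3S,4Z)-2-(4-hydroxy-3-methoxyphenyl)-4-[(4-hydroxy-3-methoxyphenyl)methylidene]oxolan-3-yl]methanol, via alkyl pinacol boronate 11 (not isolated), via silyl-protected primary alcohol 12 (not isolated)
Conditions: Pd(OAc)2 (5 mol%), B2pin2 (1.5 equiv), MeOH (2 equiv), toluene, 50 °C; then 3 M NaOH, 30% H2O2, THF, 0 °C → rt; pH 7 work-up (13 is acid-sensitive)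
Reagents that add atoms: hydrogen peroxide, OO
Why: Pd–H borylative cyclisation of a 1,6-enyne (syn H–Pd addition to the alkyne, 5-exo alkene insertion, C–B bond formation) followed by organoborane oxidation closes the oxolane, the syn addition placing the aryl trans to C3 (4Z) and insertion through a chair-like transition state with the C2 aryl pseudo-equatorial setting C3 trans to C2 (3S in 13), while the alkaline peroxide turns C–B into C–OH and cleaves the aryl silyl ether.

**Step 6**
Reactants: 13 [(2R,3S,4Z)-2-(4-hydroxy-3-methoxyphenyl)-4-[(4-hydroxy-3-methoxyphenyl)methylidene]oxolan-3-yl]methanol; 14 4-hydroxybenzoic acid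
Product: 15 [(2R,3S,4Z)-2-(4-hydroxy-3-methoxyphenyl)-4-[(4-hydroxy-3-methoxyphenyl)methylidene]oxolan-3-yl]methyl 4-hydroxybenzoate
Conditions: PPh3 (1.3 equiv), DIAD (1.3 equiv), 14 (1.5 equiv), THF, 0 °C → rt
Reagents that add atoms: none
Why: In the Mitsunobu esterification only the primary alcohol is activated as its alkoxyphosphonium ion and the carboxylic acid, far more acidic than the phenols, is the pronucleophile, so the ester forms with all three phenols free and without touching C2, C3 or the alkene.

**Compound list**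
1 | vanillin | COc1cc(C=O)ccc1O | starting material
2 | 4-[(tert-butyldimethylsilyl)oxy]-3-methoxybenzaldehyde | COc1cc(C=O)ccc1O[Si](C)(C)C(C)(C)C | intermediate
3 | vinylmagnesium bromide | C=C[Mg]Br | starting material
4 | propargyl chloroformate | C#CCOC(Cl)=O | starting material
5 | bromomagnesium 1-{4-[(tert-butyldimethylsilyl)oxy]-3-methoxyphenyl}prop-2-en-1-olate (racemic; not isolated) | C=CC(O[Mg]Br)c1ccc(O[Si](C)(C)C(C)(C)C)c(OC)c1 | intermediate
6 | 1-{4-[(tert-butyldimethylsilyl)oxy]-3-methoxyphenyl}prop-2-en-1-yl prop-2-yn-1-yl carbonate (racemic) | C=CC(OC(=O)OCC#C)c1ccc(O[Si](C)(C)C(C)(C)C)c(OC)c1 | intermediate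
7 | tert-butyl{2-methoxy-4-[(1R)-1-(prop-2-yn-1-yloxy)prop-2-en-1-yl]phenoxy}dimethylsilane | C=C[C@@H](OCC#C)c1ccc(O[Si](C)(C)C(C)(C)C)c(OC)c1 | intermediate
8 | 4-iodo-2-methoxyphenol | COc1cc(I)ccc1O | starting material
9 | 4-(3-{[(1R)-1-{4-[(tert-butyldimethylsilyl)oxy]-3-methoxyphenyl}prop-2-en-1-yl]oxy}prop-1-yn-1-yl)-2-methoxyphenol | C=C[C@@H](OCC#Cc1ccc(O)c(OC)c1)c1ccc(O[Si](C)(C)C(C)(C)C)c(OC)c1 | intermediate
10 | bis(pinacolato)diboron | CC1(C)OB(OC1(C)C)B1OC(C)(C)C(C)(C)O1 | starting material
11 | 2-{[(2R,3R,4Z)-2-{4-[(tert-butyldimethylsilyl)oxy]-3-methoxyphenyl}-4-[(4-hydroxy-3-methoxyphenyl)methylidene]oxolan-3-yl]methyl}-4,4,5,5-tetramethyl-1,3,2-dioxaborolane (not isolated; same spatial arrangement as 13, the C3 descriptor changes because CH2B ranks below C4) | COc1cc(/C=C2\CO[C@@H](c3ccc(O[Si](C)(C)C(C)(C)C)c(OC)c3)[C@@H]2CB4OC(C)(C)C(C)(C)O4)ccc1O | intermediate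
12 | [(2R,3S,4Z)-2-{4-[(tert-butyldimethylsilyl)oxy]-3-methoxyphenyl}-4-[(4-hydroxy-3-methoxyphenyl)methylidene]oxolan-3-yl]methanol (not isolated) | COc1cc(/C=C2\CO[C@@H](c3ccc(O[Si](C)(C)C(C)(C)C)c(OC)c3)[C@@H]2CO)ccc1O | intermediate
13 | [(2R,3S,4Z)-2-(4-hydroxy-3-methoxyphenyl)-4-[(4-hydroxy-3-methoxyphenyl)methylidene]oxolan-3-yl]methanol | COc1cc(/C=C2\CO[C@@H](c3ccc(O)c(OC)c3)[C@@H]2CO)ccc1O | intermediate
14 | 4-hydroxybenzoic acid | O=C(O)c1ccc(O)cc1 | starting material
15 | [(2R,3S,4Z)-2-(4-hydroxy-3-methoxyphenyl)-4-[(4-hydroxy-3-methoxyphenyl)methylidene]oxolan-3-yl]methyl 4-hydroxybenzoate (CNP0134275.2) | COc1cc(/C=C2\CO[C@@H](c3ccc(O)c(OC)c3)[C@@H]2COC(=O)c2ccc(O)cc2)ccc1O | target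

**Totals**
Total step count: 6. Longest linear sequence: 6 (1 → 2 → 6 → 7 → 9 → 13 → 15).

**Three steps most likely to fail**

Step 3 (the proposed new reaction). Enantioconvergence may be incomplete if the branched carbonate reacts with memory of its configuration. Free alkoxide may attack a second carbonate and scramble it. The terminal alkyne may bind iridium and slow the reaction. The fallback uses known chemistry, taking the stereocentre from an enzymatic kinetic resolution and making the ether by alkylation at the propargylic carbon. It sets out from 2 and comes back at 7. Vinylmagnesium bromide addition to 2 with aqueous work-up gives racemic 1-{4-[(tert-butyldimethylsilyl)oxy]-3-methoxyphenyl}prop-2-en-1-ol F1. Acylation with Candida antarctica lipase B and vinyl acetate in toluene esterifies the (R)-enantiomer and gives (1R)-1-{4-[(tert-butyldimethylsilyl)oxy]-3-methoxyphenyl}prop-2-en-1-yl acetate F2, which is separated from the unreacted (S)-alcohol. Treatment with i-Bu2AlH in CH2Cl2 at −78 °C releases (1R)-1-{4-[(tert-butyldimethylsilyl)oxy]-3-methoxyphenyl}prop-2-en-1-ol F3 without touching the aryl silyl ether. Williamson etherification with NaH and propargyl bromide in THF/DMF at 0 °C breaks no bond to the stereocentre and gives 7.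

Step 5. The Pd–H may add to the aryl alkyne with the other orientation and lead to a six-membered ring. The allyl ether may isomerise. The trans:cis ratio at C3 rests on substrate control alone. The fallback is the cobalt-catalysed hydroboration/cyclisation of 1,6-enynes with pinacolborane, a known reaction class in which the ligand rather than the substrate governs the ring-forming insertion. It sets out from 9 and comes back at 13. Co(acac)2 (5 mol%), a chiral bisphosphine from the ligand set that gives alkylboronates, and HBpin (2.2 equiv) in THF are used; the phenol is carried as its borate. This gives 2-{[(2R,3R,4Z)-2-{4-[(tert-butyldimethylsilyl)oxy]-3-methoxyphenyl}-4-({3-methoxy-4-[(4,4,5,5-tetramethyl-1,3,2-dioxaborolan-2-yl)oxy]phenyl}methylidene)oxolan-3-yl]methyl}-4,4,5,5-tetramethyl-1,3,2-dioxaborolane F4. The NaOH/H2O2 work-up of step 5 then gives 13.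

Step 6. A phenol may be alkylated in place of the carboxylate. Any adventitious acid can close 13 to a furofuran through its p-hydroxystyrene unit. The fallback is exhaustive acylation followed by selective cleavage of the phenolic esters. It sets out from 13 and comes back at 15. 4-Acetoxybenzoyl chloride (3.5 equiv) with pyridine and DMAP in CH2Cl2 gives [(2R,3S,4Z)-2-{4-[(4-acetoxybenzoyl)oxy]-3-methoxyphenyl}-4-({4-[(4-acetoxybenzoyl)oxy]-3-methoxyphenyl}methylidene)oxolan-3-yl]methyl 4-acetoxybenzoate F5. K2CO3 in MeOH at 0 °C then methanolyses the five phenolic ester groups; the alkyl benzoate survives, deactivated as soon as its own phenoxide is freed, and 15 is obtained.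

**Further compounds**
F1 | step 3 | 1-{4-[(tert-butyldimethylsilyl)oxy]-3-methoxyphenyl}prop-2-en-1-ol (racemic) | C=CC(O)c1ccc(O[Si](C)(C)C(C)(C)C)c(OC)c1
F2 | step 3 | (1R)-1-{4-[(tert-butyldimethylsilyl)oxy]-3-methoxyphenyl}prop-2-en-1-yl acetate | C=C[C@@H](OC(C)=O)c1ccc(O[Si](C)(C)C(C)(C)C)c(OC)c1
F3 | step 3 | (1R)-1-{4-[(tert-butyldimethylsilyl)oxy]-3-methoxyphenyl}prop-2-en-1-ol | C=C[C@@H](O)c1ccc(O[Si](C)(C)C(C)(C)C)c(OC)c1
F4 | step 5 | 2-{[(2R,3R,4Z)-2-{4-[(tert-butyldimethylsilyl)oxy]-3-methoxyphenyl}-4-({3-methoxy-4-[(4,4,5,5-tetramethyl-1,3,2-dioxaborolan-2-yl)oxy]phenyl}methylidene)oxolan-3-yl]methyl}-4,4,5,5-tetramethyl-1,3,2-dioxaborolane | COc1cc(/C=C2\CO[C@@H](c3ccc(O[Si](C)(C)C(C)(C)C)c(OC)c3)[C@@H]2CB4OC(C)(C)C(C)(C)O4)ccc1OB5OC(C)(C)C(C)(C)O5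
F5 | step 6 | [(2R,3S,4Z)-2-{4-[(4-acetoxybenzoyl)oxy]-3-methoxyphenyl}-4-({4-[(4-acetoxybenzoyl)oxy]-3-methoxyphenyl}methylidene)oxolan-3-yl]methyl 4-acetoxybenzoate | COc1cc(/C=C2\CO[C@@H](c3ccc(OC(=O)c4ccc(OC(C)=O)cc4)c(OC)c3)[C@@H]2COC(=O)c2ccc(OC(C)=O)cc2)ccc1OC(=O)c1ccc(OC(C)=O)cc1
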